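C2–C3 Ring Closure Route to (2R,3R)-6-Methoxyaromadendrin 3-O-Acetate

Cuts, in retrosynthetic order: the three O-benzyl groups; a temporary tert-butyl ester on C3; the C2–C3 bond of ring C; the C3–OAc and C3–CO2tBu bonds (back to an acetyl CH3); the O1–CH2 ether bond to ring B; the C6–O bond of ring A.
Forward: ring A of phloracetophenone is dressed (benzylation, para-hydroxylation, methylation). Ring B is hung on the future O1 as a 4-(benzyloxy)benzyl ether, the acetyl group is raised to an alpha-acetoxy beta-keto ester, and ring C closes last.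
Enabling feature: C2 carries O1 and sits para to the oxygen of ring B, so its C–H bond is the most hydridic one and can leave as hydride to give an oxocarbenium ion. C3 lies between C4=O and its own acetoxy oxygen and, with the helper ester, is a chelating carbon nucleophile six atoms away.
The key step is therefore an oxidative, stereoconvergent C–H/C–H coupling that needs no leaving group at C2 and no preformed enol derivative at C3.
Stereochemistry: C2 comes from a chiral copper bis(oxazoline) enolate in the key step, where the racemic precursor funnels through one planar enolate. C3 comes from acid equilibration to the diequatorial 2,3-trans isomer when the helper ester leaves.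

Key step: step 7

Assumption: the sense of induction cannot be fixed on paper for this tethered case. The ligand, 2,2'-(propane-2,2-diyl)bis(4-tert-butyl-4,5-dihydrooxazole), is defined as the enantiomer that gives the 2R series; both enantiomers are equally available, and the first run will show which is needed.

Step 1
Reactants: 1 2,4,6-trihydroxyacetophenone
Product: 2 1-[2,4-bis(benzyloxy)-6-hydroxyphenyl]ethanone
Conditions: BnBr (2.1 equiv), K2CO3 (2.2 equiv), DMF, 60 °C
Reagents that add atoms: benzyl bromide BrCc1ccccc1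
Why: Williamson etherification; the hydroxyl hydrogen-bonded to the acetyl carbonyl is the least nucleophilic, so two equivalents of BnBr should stop at the dibenzyl ether (the two ortho hydroxyls of 1 are equivalent).

Step 2
Reactants: 2 1-[2,4-bis(benzyloxy)-6-hydroxyphenyl]ethanone
Product: 4 1-[2,4-bis(benzyloxy)-3,6-dihydroxyphenyl]ethanone, via aryl sulfate 3 (not isolated)
Conditions: K2S2O8 (1.1 equiv), aq KOH, pyridine, 0 °C to rt; then aq HCl to pH 1, 85 °C
Reagents that add atoms: potassium persulfate [K+].[K+].[O-]S(=O)(=O)OOS(=O)(=O)[O-]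
Why: Elbs persulfate oxidation; the phenolate attacks the peroxide oxygen through its free para carbon, which lies between the two benzyloxy groups, and acid hydrolysis of the aryl sulfate frees the hydroquinone, so the fourth oxygen of ring A enters only at the future C6.

Step 3
Reactants: 4 1-[2,4-bis(benzyloxy)-3,6-dihydroxyphenyl]ethanone
Product: 5 1-[2,4-bis(benzyloxy)-6-hydroxy-3-methoxyphenyl]ethanone
Conditions: MeI (1.05 equiv), K2CO3 (1.1 equiv), acetone, reflux
Reagents that add atoms: iodomethane CI
Why: Williamson methylation with one equivalent of reagent; the 6-OH stays locked in its hydrogen bond to the carbonyl, so only the new 3-OH should be methylated.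

Step 4
Reactants: 5 1-[2,4-bis(benzyloxy)-6-hydroxy-3-methoxyphenyl]ethanone; 6 4-(benzyloxy)benzyl chloride
Product: 7 1-{2,4-bis(benzyloxy)-6-[4-(benzyloxy)benzyloxy]-3-methoxyphenyl}ethanone
Conditions: K2CO3 (1.5 equiv), KI (cat.), DMF, 70 °C
Reagents that add atoms: none
Why: Williamson etherification under forcing conditions alkylates the remaining chelated phenol, which is the future O1, and thereby fixes the 6-methoxy rather than the 8-methoxy pattern.

Step 5
Reactants: 7 1-{2,4-bis(benzyloxy)-6-[4-(benzyloxy)benzyloxy]-3-methoxyphenyl}ethanone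
Product: 8 tert-butyl 3-{2,4-bis(benzyloxy)-6-[4-(benzyloxy)benzyloxy]-3-methoxyphenyl}-3-oxopropanoate
Conditions: LiHMDS (2.2 equiv), THF, −78 °C; Boc2O (1.1 equiv), −78 °C to 0 °C; AcOH quench
Reagents that add atoms: di-tert-butyl dicarbonate CC(C)(C)OC(=O)OC(=O)OC(C)(C)C
Why: Crossed Claisen-type C-acylation of the lithium enolate of a methyl ketone by Boc2O; the second equivalent of base removes the product as its stabilised enolate, which should drive C-acylation and prevent a second acylation.

Step 6
Reactants: 8 tert-butyl 3-{2,4-bis(benzyloxy)-6-[4-(benzyloxy)benzyloxy]-3-methoxyphenyl}-3-oxopropanoate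
Product: 9 tert-butyl 2-acetoxy-3-{2,4-bis(benzyloxy)-6-[4-(benzyloxy)benzyloxy]-3-methoxyphenyl}-3-oxopropanoate (racemic)
Conditions: Pb(OAc)4 (1.05 equiv), CH2Cl2, 0 °C to rt
Reagents that add atoms: lead tetraacetate CC(=O)O[Pb](OC(C)=O)(OC(C)=O)OC(C)=O
Why: Lead tetraacetate alpha-acetoxylation of a beta-dicarbonyl compound through its enol; the new centre (future C3) is racemic and labile, which is harmless because step 7 passes through the planar enolate.

Step 7
Reactants: 9 tert-butyl 2-acetoxy-3-{2,4-bis(benzyloxy)-6-[4-(benzyloxy)benzyloxy]-3-methoxyphenyl}-3-oxopropanoate (racemic)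
Product: 11 tert-butyl (2R,3S)-3-acetoxy-5,7-bis(benzyloxy)-2-[4-(benzyloxy)phenyl]-6-methoxy-4-oxochromane-3-carboxylate, via oxocarbenium enolate 10 (not isolated)
Conditions: DDQ (1.2 equiv), Cu(OTf)2 (10 mol %), tBu-box (12 mol %, the enantiomer that gives 11), 2,6-dichloropyridine (1 equiv), 4 Å MS, CH2Cl2, −30 °C to 0 °C
Reagents that add atoms: none
Why: Proposed new method: DDQ removes hydride from the O1–CH2 group of 9 and Cu(OTf)2/tBu-box binds the 1,3-dicarbonyl unit as a planar chelated enolate, so that both enantiomers of the labile racemate 9 funnel into the one oxocarbenium enolate 10, whose C3 attacks C2 while DDQH− takes up the proton (net loss of H2 to DDQ). The closest known reaction type is the enantioselective intramolecular cross-dehydrogenative coupling of beta-keto esters with DDQ-generated oxocarbenium ions of benzylic or allylic alkyl ethers under divalent copper bis(oxazoline) catalysis, which gives 2-substituted tetrahydropyran-4-ones; new here are the phenolic ether oxygen and the fully substituted alpha-acetoxy nucleophile. Ring C closes in the 6-(enolendo)-endo-trig mode, with ring A twisted out of the enolate plane by its two ortho oxygens so that the cationic arm already lies over one enolate face. C2 is set by the ligand, which should leave only one of the two faces beside the ketone oxygen open to that arm, and by the E geometry of the oxocarbenium ion, which puts ring B pseudo-equatorial; C3 is set by the chelate geometry (the ester, trans to ring A, becomes pseudo-equatorial and the acetoxy group pseudo-axial) and is only temporary. The step needs site selectivity among four benzylic ether CH2 groups and C- over O-alkylation: only the O1–CH2 group has a para oxygen donor on its arene, the acyl group tempers ring A, and O-attack gives an enol acetal that should re-ionise under the Lewis acid in the Petasis–Ferrier manner and drain to the C–C product. The quaternary C3 of 11 also blocks further dehydrogenation towards the flavonol level.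

Step 8
Reactants: 11 tert-butyl (2R,3S)-3-acetoxy-5,7-bis(benzyloxy)-2-[4-(benzyloxy)phenyl]-6-methoxy-4-oxochromane-3-carboxylate
Product: 14 (2R,3R)-5,7-bis(benzyloxy)-2-[4-(benzyloxy)phenyl]-6-methoxy-4-oxochroman-3-yl acetate, via keto acid 12 (not isolated), via enol 13 (not isolated)
Conditions: TsOH (anhydrous, 0.5 equiv), toluene, 75 °C, N2 sweep
Reagents that add atoms: none
Why: Acid-mediated tert-butyl ester cleavage and beta-keto acid decarboxylation, a sequence known for flavanone-3-carboxylates with retention at C2; the enol 13 ketonises reversibly under the acid, so C3 should settle under thermodynamic control as the diequatorial 2,3-trans isomer relayed from the untouched C2.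

Step 9
Reactants: 14 (2R,3R)-5,7-bis(benzyloxy)-2-[4-(benzyloxy)phenyl]-6-methoxy-4-oxochroman-3-yl acetate
Product: 15 (2R,3R)-5,7-dihydroxy-2-(4-hydroxyphenyl)-6-methoxy-4-oxochroman-3-yl acetate (6-methoxyaromadendrin 3-O-acetate)
Conditions: H2 (1 atm), 10% Pd/C, EtOAc–THF, rt
Reagents that add atoms: none
Why: Catalytic hydrogenolysis of the three aryl benzyl ethers under neutral conditions, which should leave the alpha-acetoxy ketone, the cyclic C2–O1 bond (deactivated by the neighbouring acyloxy and carbonyl groups) and both stereocentres untouched.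

Compound list
1 | 2,4,6-trihydroxyacetophenone | CC(=O)c1c(O)cc(O)cc1O | starting material
2 | 1-[2,4-bis(benzyloxy)-6-hydroxyphenyl]ethanone | CC(=O)c1c(O)cc(OCc2ccccc2)cc1OCc1ccccc1 | intermediate
3 | potassium 3-acetyl-2,6-bis(benzyloxy)-4-hydroxyphenyl sulfate (aryl sulfate) | CC(=O)c1c(O)cc(OCc2ccccc2)c(OS(=O)(=O)[O-])c1OCc1ccccc1.[K+] | intermediate
4 | 1-[2,4-bis(benzyloxy)-3,6-dihydroxyphenyl]ethanone | CC(=O)c1c(O)cc(OCc2ccccc2)c(O)c1OCc1ccccc1 | intermediate
5 | 1-[2,4-bis(benzyloxy)-6-hydroxy-3-methoxyphenyl]ethanone | CC(=O)c1c(O)cc(OCc2ccccc2)c(OC)c1OCc1ccccc1 | intermediate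
6 | 4-(benzyloxy)benzyl chloride | ClCc1ccc(OCc2ccccc2)cc1 | starting material
7 | 1-{2,4-bis(benzyloxy)-6-[4-(benzyloxy)benzyloxy]-3-methoxyphenyl}ethanone | CC(=O)c1c(OCc2ccc(OCc3ccccc3)cc2)cc(OCc2ccccc2)c(OC)c1OCc1ccccc1 | intermediate
8 | tert-butyl 3-{2,4-bis(benzyloxy)-6-[4-(benzyloxy)benzyloxy]-3-methoxyphenyl}-3-oxopropanoate | CC(C)(C)OC(=O)CC(=O)c1c(OCc2ccc(OCc3ccccc3)cc2)cc(OCc2ccccc2)c(OC)c1OCc1ccccc1 | intermediate
9 | tert-butyl 2-acetoxy-3-{2,4-bis(benzyloxy)-6-[4-(benzyloxy)benzyloxy]-3-methoxyphenyl}-3-oxopropanoate (racemic, configurationally labile) | CC(C)(C)OC(=O)C(OC(C)=O)C(=O)c1c(OCc2ccc(OCc3ccccc3)cc2)cc(OCc2ccccc2)c(OC)c1OCc1ccccc1 | intermediate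
10 | oxocarbenium enolate: (E)-oxocarbenium ion at the former O1–CH2 group next to the chelated enolate (ester cis to the enolate oxygen), drawn as the copper-free zwitterion | CC(C)(C)OC(=O)/C(OC(C)=O)=C(\[O-])c1c(/[O+]=C/c2ccc(OCc3ccccc3)cc2)cc(OCc2ccccc2)c(OC)c1OCc1ccccc1 | intermediate
11 | tert-butyl (2R,3S)-3-acetoxy-5,7-bis(benzyloxy)-2-[4-(benzyloxy)phenyl]-6-methoxy-4-oxochromane-3-carboxylate | COc1c(OCc3ccccc3)cc2c(c1OCc1ccccc1)C(=O)[C@](OC(C)=O)(C(=O)OC(C)(C)C)[C@@H](c1ccc(OCc3ccccc3)cc1)O2 | intermediate
12 | (2R,3S)-3-acetoxy-5,7-bis(benzyloxy)-2-[4-(benzyloxy)phenyl]-6-methoxy-4-oxochromane-3-carboxylic acid (keto acid) | COc1c(OCc3ccccc3)cc2c(c1OCc1ccccc1)C(=O)[C@](OC(C)=O)(C(=O)O)[C@@H](c1ccc(OCc3ccccc3)cc1)O2 | intermediate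
13 | (2R)-5,7-bis(benzyloxy)-2-[4-(benzyloxy)phenyl]-4-hydroxy-6-methoxy-2H-chromen-3-yl acetate (enol) | COc1c(OCc3ccccc3)cc2c(c1OCc1ccccc1)C(O)=C(OC(C)=O)[C@@H](c1ccc(OCc3ccccc3)cc1)O2 | intermediate
14 | (2R,3R)-5,7-bis(benzyloxy)-2-[4-(benzyloxy)phenyl]-6-methoxy-4-oxochroman-3-yl acetate | COc1c(OCc3ccccc3)cc2c(c1OCc1ccccc1)C(=O)[C@H](OC(C)=O)[C@@H](c1ccc(OCc3ccccc3)cc1)O2 | intermediate
15 | (2R,3R)-5,7-dihydroxy-2-(4-hydroxyphenyl)-6-methoxy-4-oxochroman-3-yl acetate (6-methoxyaromadendrin 3-O-acetate) | COc1c(O)cc2c(c1O)C(=O)[C@H](OC(C)=O)[C@@H](c1ccc(O)cc1)O2 | target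

Total step count: 9. Longest linear sequence: 9 steps (from 1).

Steps most likely to fail

1. Step 7.
- **What may go wrong:** Hydride abstraction from a phenolic, less donating ether may be too slow at the temperatures where the catalyst is selective. Lewis or Brønsted acid may ionise the O1–CH2 bond, with loss of the ring B benzyl group. The crowded nucleophile may refuse the cation, or facial selectivity may be poor.
- **Fallback (known chemistry, ring C closed from the oxygen side):** It sets out from 5 and returns at 14. The chelated phenol of 5 is protected (MOMCl, NaH, DMF) to the MOM-protected acetophenone F1. Claisen–Schmidt condensation with commercial 4-(benzyloxy)benzaldehyde (KOH, EtOH) should give the (E)-chalcone F2. Juliá–Colonna epoxidation (poly-L-leucine, urea–H2O2, DBU, THF) should give the (2R,3S)-epoxy ketone F3. HCl in MeOH–THF removes the MOM group, and the freed phenol opens the epoxide at its benzylic carbon with inversion to the (2R,3R)-dihydroflavonol tribenzyl ether F4. Ac2O in pyridine then gives 14.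

2. Step 8.
- **What may go wrong:** Kinetic ketonisation of the enol may favour the 2,3-cis epimer, and equilibration at C3 may stay incomplete. Prolonged acid may open the O1–C2 bond, eroding C2, or may cleave the benzyl ether next to the carbonyl group.
- **Fallback:** It sets out from 8 and returns at 14, and it sets C3 kinetically by face selection instead of by equilibration. The copper/DDQ closure of step 7 is run on 8 itself, which lacks the acetoxy group and lies closer to the known substrate class, with whichever ligand enantiomer gives the flavanone-3-carboxylate F5. TsOH in toluene removes the ester to give the (2S)-flavanone F6. TMSOTf and Et3N in CH2Cl2 give the silyl enol ether F7. Rubottom oxidation with dimethyldioxirane should attack the face anti to ring B and, after mild acidic work-up, give the dihydroflavonol tribenzyl ether F4 already met above. Ac2O in pyridine gives 14.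

3. Step 2.
- **What may go wrong:** Conversion may be low, the electron-rich phenolate may be over-oxidised by persulfate to polymeric material, and benzyl ether may be partly lost during the hot acid hydrolysis of the sulfate.
- **Fallback:** It sets out from 2 and returns at 4 through the quinone oxidation level. PhI(OCOCF3)2 in MeCN–H2O at 0 °C oxidises the para-unsubstituted phenol to the acetylbenzoquinone F8, and Na2S2O4 in THF–H2O reduces it to the hydroquinone 4.

Further compounds
F1 | step 7 | MOM-protected acetophenone 1-[2,4-bis(benzyloxy)-3-methoxy-6-(methoxymethoxy)phenyl]ethanone | CC(=O)c1c(OCOC)cc(OCc2ccccc2)c(OC)c1OCc1ccccc1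
F2 | step 7 | (E)-chalcone (E)-1-[2,4-bis(benzyloxy)-3-methoxy-6-(methoxymethoxy)phenyl]-3-[4-(benzyloxy)phenyl]prop-2-en-1-one | COCOc1cc(OCc2ccccc2)c(OC)c(OCc2ccccc2)c1C(=O)/C=C/c1ccc(OCc2ccccc2)cc1
F3 | step 7 | (2R,3S)-epoxy ketone [2,4-bis(benzyloxy)-3-methoxy-6-(methoxymethoxy)phenyl]{(2R,3S)-3-[4-(benzyloxy)phenyl]oxiran-2-yl}methanone | COCOc1cc(OCc2ccccc2)c(OC)c(OCc2ccccc2)c1C(=O)[C@@H]1O[C@H]1c1ccc(OCc2ccccc2)cc1
F4 | step 7 | dihydroflavonol tribenzyl ether (2R,3R)-5,7-bis(benzyloxy)-2-[4-(benzyloxy)phenyl]-3-hydroxy-6-methoxychroman-4-one | COc1c(OCc3ccccc3)cc2c(c1OCc1ccccc1)C(=O)[C@H](O)[C@@H](c1ccc(OCc3ccccc3)cc1)O2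
F5 | step 8 | flavanone-3-carboxylate tert-butyl (2S,3R)-5,7-bis(benzyloxy)-2-[4-(benzyloxy)phenyl]-6-methoxy-4-oxochromane-3-carboxylate | COc1c(OCc3ccccc3)cc2c(c1OCc1ccccc1)C(=O)[C@H](C(=O)OC(C)(C)C)[C@@H](c1ccc(OCc3ccccc3)cc1)O2
F6 | step 8 | (2S)-flavanone (2S)-5,7-bis(benzyloxy)-2-[4-(benzyloxy)phenyl]-6-methoxychroman-4-one | COc1c(OCc3ccccc3)cc2c(c1OCc1ccccc1)C(=O)C[C@@H](c1ccc(OCc3ccccc3)cc1)O2
F7 | step 8 | silyl enol ether (2S)-5,7-bis(benzyloxy)-2-[4-(benzyloxy)phenyl]-6-methoxy-4-(trimethylsilyloxy)-2H-chromene | COc1c(OCc3ccccc3)cc2c(c1OCc1ccccc1)C(O[Si](C)(C)C)=C[C@@H](c1ccc(OCc3ccccc3)cc1)O2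
F8 | step 2 | acetylbenzoquinone 2-acetyl-3,5-bis(benzyloxy)cyclohexa-2,5-diene-1,4-dione | CC(=O)C1=C(OCc2ccccc2)C(=O)C(OCc2ccccc2)=CC1=O
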